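The target is cut across C2–C7 and C3–C4. The cyclohexenone C2–C3–C4(=O)–C5=C6(CH3)–C7 shares C2–C7 with the cycloheptane C1–C2–C7–C8–C9–C10–C11 and carries oxygen at C4 next to C5=C6. This is the imprint of a 1-silyloxy-3-methylcyclopentadiene adding to a C2=C3 dienophile tethered through C8. One intramolecular Diels–Alder closes both rings and sets C2 and C7; its C4–C8 bond is sacrificial. The precursor is a 5,5-disubstituted silyloxycyclopentadiene with C1, C9 and C11 preset and an E-nitroalkene. Nitrogen then lands endo at C3, antiperiplanar to C4–C8, so that after reduction a deaminative semipinacol shift moves C8 from C4 to C3, forming ring A and the enone together.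

Key step: step 16

Numbering: C1 = quaternary carbon bearing CH3 and C12H2–O; C2, C3 = ring CH; C4 = ketone carbon; C5=C6(CH3); C7 = CH; C8 = C(CH3); C9 = CH–O; C10 = CH2; C11 = CH–O; ring A = cyclobutane C2–C3–C8–C7.

Assumption: the iridium-catalysed coupling of step 1 is taken to give the anti diol (secondary OH anti to CH2OH when the chain is drawn through the vinyl group); the CH2OH arm therefore becomes C2 and the vinyl arm C12.

Design remark: an activating group that merely stays on C3 would end at a bridgehead next to the enone, where it cannot be removed through an enolate. Nitrogen is used because it can leave as N2 and so drives the C8 shift.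

Step 1
Reactants: 1 3-[(4-methoxyphenyl)methoxy]propan-1-ol; 2 2-methyl-2-vinyloxirane (isoprene monoxide, racemic)
Product: 3 (2R,3R)-2-ethenyl-5-[(4-methoxyphenyl)methoxy]-2-methylpentane-1,3-diol
Conditions: [Ir(cod)Cl]2, Tol-BINAP (the antipode giving the 2R,3R diol), 4-cyano-3-nitrobenzoic acid, K3PO4, THF, 60 °C
Reagents that add atoms: none
Why: Iridium-catalysed redox-triggered tert-(hydroxy)prenylation (transfer-hydrogenative carbonyl allylation): dehydrogenation of 1 gives the aldehyde, the reduced iridium centre opens racemic 2 to interconverting σ-allyliridium isomers, the (E)-isomer adds through a closed chair transition state so that C11–OH and the CH2OH arm come out anti, and the ligand antipode fixes C1 and C11 together.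

Step 2
Reactants: 3 (2R,3R)-2-ethenyl-5-[(4-methoxyphenyl)methoxy]-2-methylpentane-1,3-diol
Product: 4 (3R,4R)-4-({[tert-butyl(dimethyl)silyl]oxy}methyl)-1-[(4-methoxyphenyl)methoxy]-4-methylhex-5-en-3-ol
Conditions: TBSCl (1.05 equiv), imidazole, CH2Cl2, −20 → 0 °C
Reagents that add atoms: tert-butyldimethylsilyl chloride, CC(C)(C)[Si](C)(C)Cl
Why: Selective silylation: the primary hydroxyl reacts far faster than the neopentyl secondary C11–OH, which marks the CH2OH arm as latent C2.

Step 3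
Reactants: 4 (3R,4R)-4-({[tert-butyl(dimethyl)silyl]oxy}methyl)-1-[(4-methoxyphenyl)methoxy]-4-methylhex-5-en-3-ol
Product: 6 (2R,3R)-2-({[tert-butyl(dimethyl)silyl]oxy}methyl)-5-[(4-methoxyphenyl)methoxy]-2-methylpentane-1,3-diol, via ozonide 5 (not isolated)
Conditions: O3, CH2Cl2, −78 °C (Sudan III end point); then NaBH4, MeOH, −78 → 0 °C
Reagents that add atoms: ozone, [O-][O+]=O
Why: Ozonolysis of the monosubstituted alkene with reductive work-up turns the vinyl arm into the C12 hydroxymethyl group without touching a stereocentre, the indicator end point sparing the electron-rich aryl ether.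

Step 4
Reactants: 6 (2R,3R)-2-({[tert-butyl(dimethyl)silyl]oxy}methyl)-5-[(4-methoxyphenyl)methoxy]-2-methylpentane-1,3-diol
Product: 7 tert-butyl{[(4R,5R)-4-{2-[(4-methoxyphenyl)methoxy]ethyl}-2,2,5-trimethyl-1,3-dioxan-5-yl]methoxy}dimethylsilane
Conditions: 2,2-dimethoxypropane, PPTS (cat.), CH2Cl2, 23 °C
Reagents that add atoms: 2,2-dimethoxypropane, COC(C)(C)OC
Why: Acid-catalysed transketalisation closes the six-membered acetonide over the C11/C12 1,3-diol, and its chair holds the two tether arms (C10 and C2) gauche.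

Step 5
Reactants: 7 tert-butyl{[(4R,5R)-4-{2-[(4-methoxyphenyl)methoxy]ethyl}-2,2,5-trimethyl-1,3-dioxan-5-yl]methoxy}dimethylsilane
Product: 8 2-[(4R,5R)-5-({[tert-butyl(dimethyl)silyl]oxy}methyl)-2,2,5-trimethyl-1,3-dioxan-4-yl]ethan-1-ol
Conditions: DDQ, CH2Cl2/pH 7 buffer, 0 → 23 °C
Reagents that add atoms: none
Why: Oxidative cleavage of the p-methoxybenzyl ether (benzylic hydride abstraction, then hydrolysis of the oxocarbenium ion) leaves the silyl ether and the ketal intact.

Step 6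
Reactants: 8 2-[(4R,5R)-5-({[tert-butyl(dimethyl)silyl]oxy}methyl)-2,2,5-trimethyl-1,3-dioxan-4-yl]ethan-1-ol
Product: 9 [(4R,5R)-5-({[tert-butyl(dimethyl)silyl]oxy}methyl)-2,2,5-trimethyl-1,3-dioxan-4-yl]acetaldehyde
Conditions: Dess–Martin periodinane, NaHCO3, CH2Cl2, 0 → 23 °C
Reagents that add atoms: none
Why: Buffered Dess–Martin oxidation gives the β-alkoxy aldehyde (C9) without β-elimination.

Step 7
Reactants: 10 3-methylcyclopent-2-en-1-one
Product: 12 1-methyl-3-(trimethylsilyloxy)cyclopenta-1,3-diene, via lithium dienolate 11 (not isolated)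
Conditions: LiN(iPr)2, THF, −78 °C; then TMSCl, −78 → 0 °C
Reagents that add atoms: chlorotrimethylsilane, C[Si](C)(C)Cl
Why: Kinetic deprotonation of the enone at the α′-carbon (future C8) and O-silylation of the cross-conjugated enolate give the silyl dienol ether.

Step 8
Reactants: 9 [(4R,5R)-5-({[tert-butyl(dimethyl)silyl]oxy}methyl)-2,2,5-trimethyl-1,3-dioxan-4-yl]acetaldehyde; 12 1-methyl-3-(trimethylsilyloxy)cyclopenta-1,3-diene
Product: 13 5-{(1R)-2-[(4R,5R)-5-({[tert-butyl(dimethyl)silyl]oxy}methyl)-2,2,5-trimethyl-1,3-dioxan-4-yl]-1-hydroxyethyl}-3-methylcyclopent-2-en-1-one (both C8 epimers)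
Conditions: BF3·OEt2, CH2Cl2, −78 °C; aq. NaHCO3
Reagents that add atoms: none
Why: Mukaiyama aldol addition through an open transition state, in which the BF3-bound β-alkoxy aldehyde is attacked on the face given by the dipole-minimised 1,3-anti induction model, sets C9 (R) anti to C11–O; the C8–H centre is irrelevant because it is enolised in step 9.

Step 9
Reactants: 13 5-{(1R)-2-[(4R,5R)-5-({[tert-butyl(dimethyl)silyl]oxy}methyl)-2,2,5-trimethyl-1,3-dioxan-4-yl]-1-hydroxyethyl}-3-methylcyclopent-2-en-1-one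
Product: 15 (5S)-5-{(1R)-2-[(4R,5R)-5-({[tert-butyl(dimethyl)silyl]oxy}methyl)-2,2,5-trimethyl-1,3-dioxan-4-yl]-1-hydroxyethyl}-3,5-dimethylcyclopent-2-en-1-one, via dilithium aldolate enolate 14 (not isolated)
Conditions: LiN(iPr)2 (2.3 equiv), THF, −78 °C; then MeI, −78 → −30 °C
Reagents that add atoms: iodomethane, CI
Why: Fráter–Seebach-type alkylation of the aldol dianion: the lithium chelate between the C4 enolate oxygen and the C9 alkoxide is methylated at C8 on the face opposite the C10 chain, which should set the quaternary centre C8 (S) with CH3 anti to C9–O, and the dianion cannot undergo retro-aldol cleavage.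

Step 10
Reactants: 15 (5S)-5-{(1R)-2-[(4R,5R)-5-({[tert-butyl(dimethyl)silyl]oxy}methyl)-2,2,5-trimethyl-1,3-dioxan-4-yl]-1-hydroxyethyl}-3,5-dimethylcyclopent-2-en-1-one
Product: 16 (5S)-5-{(1R)-1-{[tert-butyl(dimethyl)silyl]oxy}-2-[(4R,5R)-5-({[tert-butyl(dimethyl)silyl]oxy}methyl)-2,2,5-trimethyl-1,3-dioxan-4-yl]ethyl}-3,5-dimethylcyclopent-2-en-1-one
Conditions: TBSOTf, 2,6-lutidine, CH2Cl2, −78 → 0 °C
Reagents that add atoms: tert-butyldimethylsilyl trifluoromethanesulfonate, CC(C)(C)[Si](C)(C)OS(=O)(=O)C(F)(F)F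
Why: Silyl triflate with a hindered base silylates the congested C9 hydroxyl, giving the ether that C9 must carry during the cycloaddition (a C9 ketone on the sp3 diene carbon would invite 1,5-acyl migration).

Step 11
Reactants: 16 (5S)-5-{(1R)-1-{[tert-butyl(dimethyl)silyl]oxy}-2-[(4R,5R)-5-({[tert-butyl(dimethyl)silyl]oxy}methyl)-2,2,5-trimethyl-1,3-dioxan-4-yl]ethyl}-3,5-dimethylcyclopent-2-en-1-one
Product: 17 (5S)-5-{(1R)-1-{[tert-butyl(dimethyl)silyl]oxy}-2-[(4R,5S)-5-(hydroxymethyl)-2,2,5-trimethyl-1,3-dioxan-4-yl]ethyl}-3,5-dimethylcyclopent-2-en-1-one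
Conditions: HF·pyridine, pyridine, THF, 0 °C
Reagents that add atoms: none
Why: Buffered fluoride desilylation is selective for the primary silyl ether, because the C9 silyl ether next to the quaternary C8 reacts far more slowly.

Step 12
Reactants: 17 (5S)-5-{(1R)-1-{[tert-butyl(dimethyl)silyl]oxy}-2-[(4R,5S)-5-(hydroxymethyl)-2,2,5-trimethyl-1,3-dioxan-4-yl]ethyl}-3,5-dimethylcyclopent-2-en-1-one
Product: 18 (4R,5S)-4-{(2R)-2-{[tert-butyl(dimethyl)silyl]oxy}-2-[(1S)-1,4-dimethyl-2-oxocyclopent-3-en-1-yl]ethyl}-2,2,5-trimethyl-1,3-dioxane-5-carbaldehyde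
Conditions: Dess–Martin periodinane, NaHCO3, CH2Cl2, 23 °C
Reagents that add atoms: none
Why: Dess–Martin oxidation gives the non-enolisable α-quaternary aldehyde (C2).

Step 13
Reactants: 18 (4R,5S)-4-{(2R)-2-{[tert-butyl(dimethyl)silyl]oxy}-2-[(1S)-1,4-dimethyl-2-oxocyclopent-3-en-1-yl]ethyl}-2,2,5-trimethyl-1,3-dioxane-5-carbaldehyde; 19 nitromethane
Product: 20 (5S)-5-{(1R)-1-{[tert-butyl(dimethyl)silyl]oxy}-2-[(4R,5R)-5-(1-hydroxy-2-nitroethyl)-2,2,5-trimethyl-1,3-dioxan-4-yl]ethyl}-3,5-dimethylcyclopent-2-en-1-one (both carbinol epimers)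
Conditions: MeNO2 (excess), 1,1,3,3-tetramethylguanidine (cat.), THF, 0 °C
Reagents that add atoms: none
Why: Henry (nitroaldol) addition to the non-enolisable aldehyde supplies C3 with its nitrogen; the new carbinol centre is lost in step 14.

Step 14
Reactants: 20 (5S)-5-{(1R)-1-{[tert-butyl(dimethyl)silyl]oxy}-2-[(4R,5R)-5-(1-hydroxy-2-nitroethyl)-2,2,5-trimethyl-1,3-dioxan-4-yl]ethyl}-3,5-dimethylcyclopent-2-en-1-one
Product: 21 (5S)-5-{(1R)-1-{[tert-butyl(dimethyl)silyl]oxy}-2-[(4R,5S)-2,2,5-trimethyl-5-[(E)-2-nitroethenyl]-1,3-dioxan-4-yl]ethyl}-3,5-dimethylcyclopent-2-en-1-one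
Conditions: MsCl, Et3N, CH2Cl2, −20 → 0 °C
Reagents that add atoms: none
Why: Mesylation and E1cB elimination of the β-nitro alcohol give the conjugated (E)-nitroalkene, the only geometry tolerated next to the quaternary C1.

Step 15
Reactants: 21 (5S)-5-{(1R)-1-{[tert-butyl(dimethyl)silyl]oxy}-2-[(4R,5S)-2,2,5-trimethyl-5-[(E)-2-nitroethenyl]-1,3-dioxan-4-yl]ethyl}-3,5-dimethylcyclopent-2-en-1-one
Product: 22 tert-butyl{(1R)-1-[(1S)-1,3-dimethyl-5-(trimethylsilyloxy)cyclopenta-2,4-dien-1-yl]-2-[(4R,5S)-2,2,5-trimethyl-5-[(E)-2-nitroethenyl]-1,3-dioxan-4-yl]ethoxy}dimethylsilane (the Diels–Alder precursor; C1 S, C8 S, C9 R, C11 R)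
Conditions: TMSOTf, Et3N, CH2Cl2, 0 °C; cold NaHCO3 work-up, used at once
Reagents that add atoms: trimethylsilyl trifluoromethanesulfonate, C[Si](C)(C)OS(=O)(=O)C(F)(F)F
Why: O-silylation of the enone and γ-deprotonation at C7, the only ring position available because C8 is quaternary, give the 1-silyloxy-3-methylcyclopentadiene.

Step 16
Reactants: 22 tert-butyl{(1R)-1-[(1S)-1,3-dimethyl-5-(trimethylsilyloxy)cyclopenta-2,4-dien-1-yl]-2-[(4R,5S)-2,2,5-trimethyl-5-[(E)-2-nitroethenyl]-1,3-dioxan-4-yl]ethoxy}dimethylsilane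
Product: 23 tricyclic norbornene adduct (bridgeheads C4 and C7, alkene C5=C6, one-carbon bridge C8) with C4–OSiMe3, endo C3–NO2, C9–OTBS and the C11–O/C12–O acetonide; (1S,2R,3R,4R,7R,8S,9R,11R)
Conditions: toluene (0.005 M), BHT (cat.), 90 °C, sealed tube
Reagents that add atoms: none
Why: A concerted, asynchronous normal-demand [4+2] cycloaddition in which the oxygen-raised HOMO of the diene C4=C5–C6=C7 meets the nitro-lowered LUMO of C2=C3, the C2–C7 bond running ahead of C3–C4; the closest known reaction type is the intramolecular Diels–Alder reaction of 5,5-disubstituted cyclopentadienes with an activated alkene tethered through the sp3 ring carbon. The cyclohexene ring C2–C3–C4–C5–C6–C7 closes as the cycloaddition ring itself, and the cycloheptane C1–C2–C7–C8–C9–C10–C11 closes through the four-atom tether C9–C10–C11–C1, held gauche at C11–C1 by the acetonide chair. C7 and C4 are set by C8 (S), because the tether can only deliver the dienophile to the diene face that carries C9; C2 is set by the exo position that the same short tether forces on C1, and the E geometry then puts NO2 endo at C3, antiperiplanar to C4–C8. The tether does not decide regiochemistry, since C4 and C7 both flank C8: C2-to-C7 bonding is secured by polarity (C7 is the nucleophilic terminus remote from OSiMe3, C2 the electrophilic β-carbon of the nitroalkene) and by the greater hindrance of the oxygenated terminus. The quaternary C8 excludes 1,5-hydrogen shifts of the diene, the C9 silyl ether excludes 1,5-acyl migration, and neutral conditions keep the acidic C3–H from epimerising.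

Step 17
Reactants: 23 tricyclic norbornene adduct (C4–OSiMe3, endo C3–NO2)
Product: 24 tricyclic amino alcohol: the same norbornene with endo C3–NH2 and free bridgehead C4–OH, C9–OTBS and acetonide retained; (1S,2R,3R,4R,7R,8S,9R,11R)
Conditions: Zn dust, AcOH, THF/H2O, 0 → 23 °C
Reagents that add atoms: none
Why: Dissolving-metal reduction of the secondary nitro group under acidic conditions (no nitronate, hence neither epimerisation at C3 nor retro-Henry cleavage of C3–C4) gives the endo amine, and the aqueous acid cleaves the labile bridgehead trimethylsilyl ether.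

Step 18
Reactants: 24 tricyclic amino alcohol (endo C3–NH2, C4–OH)
Product: 26 tricyclic enone with the target skeleton (cyclobutane C2–C3–C8–C7, C4 ketone, C5=C6), C9–OTBS and the C11–O/C12–O acetonide; (1S,2S,3R,7R,8R,9R,11R), via diazonium acetate 25 (not isolated)
Conditions: NaNO2, AcOH/H2O, 0 °C
Reagents that add atoms: none
Why: Tiffeneau–Demjanov-type deaminative semipinacol rearrangement: the endo C3 diazonium group leaves antiperiplanar to the C4–C8 bond, which migrates with retention at C8 and inversion at C3 under the push of the C4 hydroxyl (the developing carbonyl is conjugated with C5=C6), so that ring A and the enone arise together and C3 and C8 take the only configuration the cage allows.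

Step 19
Reactants: 26 tricyclic enone (C9–OTBS, acetonide)
Product: 27 triol: the tricyclic enone with free C9–OH, C11–OH and C12–OH; (1S,2S,3R,7R,8R,9R,11R)
Conditions: aq. HF (48%), MeCN, 0 → 23 °C
Reagents that add atoms: none
Why: Aqueous HF cleaves the hindered C9 silyl ether and hydrolyses the acetonide in one operation, and no hydroxyl is β to the ketone, so retro-aldol cleavage is not available.

Step 20
Reactants: 27 tricyclic enone triol (C9–OH, C11–OH, C12–OH); 28 angelic acid ((2Z)-2-methylbut-2-enoic acid, three molecules incorporated)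
Product: 30 CNP0266467.1 (9,11,12-tri-O-angeloyl tricyclic enone; 1S,2S,3R,7R,8R,9R,11R), via angeloyl trichlorobenzoyl anhydride 29 (not isolated)
Conditions: 28 (4.5 equiv), 2,4,6-trichlorobenzoyl chloride (4.5 equiv), Et3N (9 equiv), toluene, 23 °C; then 27, 80 °C
Reagents that add atoms: two further molecules of angelic acid (the first is reactant 28), C/C=C(/C)C(=O)O.C/C=C(/C)C(=O)O
Why: Yamaguchi-type acylation with the preformed mixed anhydride of angelic acid, run without a nucleophilic catalyst to suppress Z-to-E isomerisation to the tiglate, should esterify all three hydroxyls, each hydroxyl consuming one molecule of anhydride 29 and so one molecule of angelic acid.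

Compound list
1 | 3-[(4-methoxyphenyl)methoxy]propan-1-ol | COc1ccc(COCCCO)cc1 | starting material
2 | 2-methyl-2-vinyloxirane (isoprene monoxide, racemic) | CC1(C=C)CO1 | starting material
3 | (2R,3R)-2-ethenyl-5-[(4-methoxyphenyl)methoxy]-2-methylpentane-1,3-diol | C=C[C@](C)(CO)[C@H](O)CCOCc1ccc(OC)cc1 | intermediate
4 | (3R,4R)-4-({[tert-butyl(dimethyl)silyl]oxy}methyl)-1-[(4-methoxyphenyl)methoxy]-4-methylhex-5-en-3-ol | C=C[C@](C)(CO[Si](C)(C)C(C)(C)C)[C@H](O)CCOCc1ccc(OC)cc1 | intermediate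
5 | ozonide of 4 (1,2,4-trioxolane on the former vinyl carbons, both epimers at the trioxolane carbon) | C1OC(OO1)[C@](C)(CO[Si](C)(C)C(C)(C)C)[C@H](O)CCOCc2ccc(OC)cc2 | intermediate (not isolated)
6 | (2R,3R)-2-({[tert-butyl(dimethyl)silyl]oxy}methyl)-5-[(4-methoxyphenyl)methoxy]-2-methylpentane-1,3-diol | OC[C@](C)(CO[Si](C)(C)C(C)(C)C)[C@H](O)CCOCc1ccc(OC)cc1 | intermediate
7 | tert-butyl{[(4R,5R)-4-{2-[(4-methoxyphenyl)methoxy]ethyl}-2,2,5-trimethyl-1,3-dioxan-5-yl]methoxy}dimethylsilane | CC1(C)OC[C@](C)(CO[Si](C)(C)C(C)(C)C)[C@@H](CCOCc2ccc(OC)cc2)O1 | intermediate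
8 | 2-[(4R,5R)-5-({[tert-butyl(dimethyl)silyl]oxy}methyl)-2,2,5-trimethyl-1,3-dioxan-4-yl]ethan-1-ol | CC1(C)OC[C@](C)(CO[Si](C)(C)C(C)(C)C)[C@@H](CCO)O1 | intermediate
9 | [(4R,5R)-5-({[tert-butyl(dimethyl)silyl]oxy}methyl)-2,2,5-trimethyl-1,3-dioxan-4-yl]acetaldehyde | CC1(C)OC[C@](C)(CO[Si](C)(C)C(C)(C)C)[C@@H](CC=O)O1 | intermediate
10 | 3-methylcyclopent-2-en-1-one | CC1=CC(=O)CC1 | starting material
11 | lithium dienolate of 10 (O–Li on the former carbonyl, cross-conjugated) | CC1=CC(O[Li])=CC1 | intermediate (not isolated)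
12 | 1-methyl-3-(trimethylsilyloxy)cyclopenta-1,3-diene | CC1=CC(O[Si](C)(C)C)=CC1 | intermediate
13 | 5-{(1R)-2-[(4R,5R)-5-({[tert-butyl(dimethyl)silyl]oxy}methyl)-2,2,5-trimethyl-1,3-dioxan-4-yl]-1-hydroxyethyl}-3-methylcyclopent-2-en-1-one (both C8 epimers) | CC1=CC(=O)C(C1)[C@H](O)C[C@H]2OC(C)(C)OC[C@]2(C)CO[Si](C)(C)C(C)(C)C | intermediate
14 | dilithium dianion of 13 (C4 enolate, C9 alkoxide) | CC1=CC(O[Li])=C(C1)[C@H](O[Li])C[C@H]2OC(C)(C)OC[C@]2(C)CO[Si](C)(C)C(C)(C)C | intermediate (not isolated)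
15 | (5S)-5-{(1R)-2-[(4R,5R)-5-({[tert-butyl(dimethyl)silyl]oxy}methyl)-2,2,5-trimethyl-1,3-dioxan-4-yl]-1-hydroxyethyl}-3,5-dimethylcyclopent-2-en-1-one | CC1=CC(=O)[C@@](C)(C1)[C@H](O)C[C@H]2OC(C)(C)OC[C@]2(C)CO[Si](C)(C)C(C)(C)C | intermediate
16 | (5S)-5-{(1R)-1-{[tert-butyl(dimethyl)silyl]oxy}-2-[(4R,5R)-5-({[tert-butyl(dimethyl)silyl]oxy}methyl)-2,2,5-trimethyl-1,3-dioxan-4-yl]ethyl}-3,5-dimethylcyclopent-2-en-1-one | CC1=CC(=O)[C@@](C)(C1)[C@H](O[Si](C)(C)C(C)(C)C)C[C@H]2OC(C)(C)OC[C@]2(C)CO[Si](C)(C)C(C)(C)C | intermediate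
17 | (5S)-5-{(1R)-1-{[tert-butyl(dimethyl)silyl]oxy}-2-[(4R,5S)-5-(hydroxymethyl)-2,2,5-trimethyl-1,3-dioxan-4-yl]ethyl}-3,5-dimethylcyclopent-2-en-1-one | CC1=CC(=O)[C@@](C)(C1)[C@H](O[Si](C)(C)C(C)(C)C)C[C@H]2OC(C)(C)OC[C@]2(C)CO | intermediate
18 | (4R,5S)-4-{(2R)-2-{[tert-butyl(dimethyl)silyl]oxy}-2-[(1S)-1,4-dimethyl-2-oxocyclopent-3-en-1-yl]ethyl}-2,2,5-trimethyl-1,3-dioxane-5-carbaldehyde | CC1=CC(=O)[C@@](C)(C1)[C@H](O[Si](C)(C)C(C)(C)C)C[C@H]2OC(C)(C)OC[C@]2(C)C=O | intermediate
19 | nitromethane | C[N+](=O)[O-] | starting material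
20 | (5S)-5-{(1R)-1-{[tert-butyl(dimethyl)silyl]oxy}-2-[(4R,5R)-5-(1-hydroxy-2-nitroethyl)-2,2,5-trimethyl-1,3-dioxan-4-yl]ethyl}-3,5-dimethylcyclopent-2-en-1-one (both carbinol epimers) | CC1=CC(=O)[C@@](C)(C1)[C@H](O[Si](C)(C)C(C)(C)C)C[C@H]2OC(C)(C)OC[C@]2(C)C(O)C[N+](=O)[O-] | intermediate
21 | (5S)-5-{(1R)-1-{[tert-butyl(dimethyl)silyl]oxy}-2-[(4R,5S)-2,2,5-trimethyl-5-[(E)-2-nitroethenyl]-1,3-dioxan-4-yl]ethyl}-3,5-dimethylcyclopent-2-en-1-one | CC1=CC(=O)[C@@](C)(C1)[C@H](O[Si](C)(C)C(C)(C)C)C[C@H]2OC(C)(C)OC[C@]2(C)/C=C/[N+](=O)[O-] | intermediate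
22 | tert-butyl{(1R)-1-[(1S)-1,3-dimethyl-5-(trimethylsilyloxy)cyclopenta-2,4-dien-1-yl]-2-[(4R,5S)-2,2,5-trimethyl-5-[(E)-2-nitroethenyl]-1,3-dioxan-4-yl]ethoxy}dimethylsilane (Diels–Alder precursor) | CC1=C[C@@](C)([C@H](O[Si](C)(C)C(C)(C)C)C[C@H]2OC(C)(C)OC[C@]2(C)/C=C/[N+](=O)[O-])C(O[Si](C)(C)C)=C1 | intermediate
23 | tricyclic norbornene adduct with C4–OSiMe3, endo C3–NO2, C9–OTBS and C11/C12 acetonide; (1S,2R,3R,4R,7R,8S,9R,11R) | CC1(C)OC[C@]2(C)[C@@H]3[C@@H]([N+](=O)[O-])[C@@]4(O[Si](C)(C)C)C=C(C)[C@@H]3[C@@]4(C)[C@H](O[Si](C)(C)C(C)(C)C)C[C@H]2O1 | intermediate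
24 | tricyclic amino alcohol with endo C3–NH2 and bridgehead C4–OH; (1S,2R,3R,4R,7R,8S,9R,11R) | CC1(C)OC[C@]2(C)[C@@H]3[C@@H](N)[C@@]4(O)C=C(C)[C@@H]3[C@@]4(C)[C@H](O[Si](C)(C)C(C)(C)C)C[C@H]2O1 | intermediate
25 | C3 diazonium acetate of 24 | CC1(C)OC[C@]2(C)[C@@H]3[C@@H]([N+]#N)[C@@]4(O)C=C(C)[C@@H]3[C@@]4(C)[C@H](O[Si](C)(C)C(C)(C)C)C[C@H]2O1.CC(=O)[O-] | intermediate (not isolated)
26 | tricyclic enone with cyclobutane C2–C3–C8–C7, C9–OTBS and C11/C12 acetonide; (1S,2S,3R,7R,8R,9R,11R) | CC1(C)OC[C@]2(C)[C@@H]3[C@H]4C(=O)C=C(C)[C@@H]3[C@@]4(C)[C@H](O[Si](C)(C)C(C)(C)C)C[C@H]2O1 | intermediate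
27 | tricyclic enone triol (C9–OH, C11–OH, C12–OH); (1S,2S,3R,7R,8R,9R,11R) | OC[C@]1(C)[C@@H]2[C@H]3C(=O)C=C(C)[C@@H]2[C@@]3(C)[C@H](O)C[C@H]1O | intermediate
28 | angelic acid, (2Z)-2-methylbut-2-enoic acid | C/C=C(/C)C(=O)O | starting material
29 | (2Z)-2-methylbut-2-enoic 2,4,6-trichlorobenzoic anhydride | C/C=C(/C)C(=O)OC(=O)c1c(Cl)cc(Cl)cc1Cl | intermediate (not isolated)
30 | CNP0266467.1, tris-angelate of 27; (1S,2S,3R,7R,8R,9R,11R) | C/C=C(/C)C(=O)OC[C@]1(C)[C@@H]2[C@H]3C(=O)C=C(C)[C@@H]2[C@@]3(C)[C@H](OC(=O)/C(C)=C\C)C[C@H]1OC(=O)/C(C)=C\C | target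

Total step count: 20. Longest linear sequence: 19 steps (steps 1–6 and 8–20); step 7 is a one-step branch.

Steps most likely to fail

Step 16 (key step). The tethered cycloaddition has to join C2 and C7, each next to a quaternary carbon, through a seven-membered tether ring. It may be slower than intermolecular oligomerisation or decomposition of the nitroalkene and the silyl dienol ether, or C2 may bond to C4 instead of C7. The fallback replaces thermal activation by chelating Lewis-acid activation at low temperature and sets out from aldehyde 18. Masamune–Roush olefination with diethyl [2-oxo-2-(2-oxo-1,3-oxazolidin-3-yl)ethyl]phosphonate (LiCl, iPr2NEt, MeCN) would give the (E)-N-enoyl oxazolidinone F1. TMSOTf/Et3N would give the silyloxydiene imide F2. Me2AlCl (CH2Cl2, −78 → −30 °C) should promote the same intramolecular [4+2] to the adduct imide F3, with the acyl group endo at C3. LiOH/H2O2 would remove the auxiliary and the bridgehead silyl group to give the hydroxy acid F4. Curtius rearrangement (DPPA, Et3N, toluene, 80 °C, retention at C3) would give the isocyanate F5, and its hydrolysis (aq. LiOH, THF) comes back to the route at amino alcohol 24.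

Step 18. Loss of nitrogen may outrun migration, giving a free C3 cation that is captured by solvent or relieved by a shift of the vinylic C5 or of hydride instead of the C8 shift that builds the strained cyclobutane. The fallback is a base-induced semipinacol of an endo sulfonate, in which no free cation can form; it sets out from aldehyde 18. Takai–Utimoto-type boryl olefination (CrCl2, LiI, Cl2CHB(pin), THF) would give the (E)-alkenylboronate F6, and TMSOTf/Et3N the silyloxydiene boronate F7. The thermal intramolecular Diels–Alder reaction (xylene, 140–170 °C; a weaker dienophile, hence more forcing) would give the endo boronate adduct F8. NaBO3·4H2O (THF/H2O) oxidises C–B with retention and removes the bridgehead silyl group to give the endo diol F9. MsCl/Et3N sulfonylates only the secondary hydroxyl to give the mesylate F10. KOtBu (THF, 0 °C) then deprotonates the C4 hydroxyl, and the C4–C8 bond, antiperiplanar to the mesylate, migrates to come back to the route at enone 26.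

Step 9. Incomplete second deprotonation would leave a monoanionic aldolate that fragments by retro-aldol on warming, and methylation may show poor facial selectivity at C8 or compete with γ-deprotonation. The fallback installs the methyl group before the C8–C9 bond is made and sets out from enone 10 and aldehyde 9. LiN(iPr)2/MeI would convert 10 into 3,5-dimethylcyclopent-2-en-1-one F11, and LiN(iPr)2/TMSCl would give its silyl dienol ether F12. Mukaiyama aldol addition of F12 to 9 (BF3·OEt2, CH2Cl2, −78 °C) forms the quaternary C8 directly under the same 1,3-anti induction at C9. The C8 epimers would be separated by chromatography, and the required one is compound 15, where the fallback comes back to the route.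

Further compounds
F1 | step 16 | (E)-N-enoyl oxazolidinone of the C2 arm (enone, C9–OTBS, acetonide retained) | CC1=CC(=O)[C@@](C)(C1)[C@H](O[Si](C)(C)C(C)(C)C)C[C@H]2OC(C)(C)OC[C@]2(C)/C=C/C(=O)N3CCOC3=O
F2 | step 16 | 1-(trimethylsilyloxy)cyclopentadiene carrying the (E)-N-enoyl oxazolidinone | CC1=C[C@@](C)([C@H](O[Si](C)(C)C(C)(C)C)C[C@H]2OC(C)(C)OC[C@]2(C)/C=C/C(=O)N3CCOC3=O)C(O[Si](C)(C)C)=C1
F3 | step 16 | norbornene adduct with endo C3 acyl oxazolidinone and C4–OSiMe3 | CC1(C)OC[C@]2(C)[C@@H]3[C@@H](C(=O)N5CCOC5=O)[C@@]4(O[Si](C)(C)C)C=C(C)[C@@H]3[C@@]4(C)[C@H](O[Si](C)(C)C(C)(C)C)C[C@H]2O1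
F4 | step 16 | norbornene endo C3 carboxylic acid with free C4–OH | CC1(C)OC[C@]2(C)[C@@H]3[C@@H](C(=O)O)[C@@]4(O)C=C(C)[C@@H]3[C@@]4(C)[C@H](O[Si](C)(C)C(C)(C)C)C[C@H]2O1
F5 | step 16 | norbornene endo C3 isocyanate with free C4–OH | CC1(C)OC[C@]2(C)[C@@H]3[C@@H](N=C=O)[C@@]4(O)C=C(C)[C@@H]3[C@@]4(C)[C@H](O[Si](C)(C)C(C)(C)C)C[C@H]2O1
F6 | step 18 | (E)-alkenyl pinacolboronate of the C2 arm (enone, C9–OTBS, acetonide retained) | CC1=CC(=O)[C@@](C)(C1)[C@H](O[Si](C)(C)C(C)(C)C)C[C@H]2OC(C)(C)OC[C@]2(C)/C=C/B3OC(C)(C)C(C)(C)O3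
F7 | step 18 | 1-(trimethylsilyloxy)cyclopentadiene carrying the (E)-alkenyl pinacolboronate | CC1=C[C@@](C)([C@H](O[Si](C)(C)C(C)(C)C)C[C@H]2OC(C)(C)OC[C@]2(C)/C=C/B3OC(C)(C)C(C)(C)O3)C(O[Si](C)(C)C)=C1
F8 | step 18 | norbornene adduct with endo C3 pinacolboronate and C4–OSiMe3 | CC1(C)OC[C@]2(C)[C@@H]3[C@@H](B5OC(C)(C)C(C)(C)O5)[C@@]4(O[Si](C)(C)C)C=C(C)[C@@H]3[C@@]4(C)[C@H](O[Si](C)(C)C(C)(C)C)C[C@H]2O1
F9 | step 18 | norbornene diol with endo C3–OH and bridgehead C4–OH | CC1(C)OC[C@]2(C)[C@@H]3[C@@H](O)[C@@]4(O)C=C(C)[C@@H]3[C@@]4(C)[C@H](O[Si](C)(C)C(C)(C)C)C[C@H]2O1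
F10 | step 18 | norbornene endo C3 mesylate with bridgehead C4–OH | CC1(C)OC[C@]2(C)[C@@H]3[C@@H](OS(C)(=O)=O)[C@@]4(O)C=C(C)[C@@H]3[C@@]4(C)[C@H](O[Si](C)(C)C(C)(C)C)C[C@H]2O1
F11 | step 9 | 3,5-dimethylcyclopent-2-en-1-one (racemic) | CC1=CC(=O)C(C)C1
F12 | step 9 | 1,4-dimethyl-2-(trimethylsilyloxy)cyclopenta-1,3-diene | CC1=CC(O[Si](C)(C)C)=C(C)C1
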